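**Plan**

- Retrosynthesis: take off the two O-benzyl groups and the O-silyl group and add a sacrificial second CO2Me at C2. Ring B of the tetralin is then cut at C1–C2 and the pendant guaiacyl ring at C1–C1' in one operation. The open chain is cut at C2–C3 (aldehyde alpha-carbon plus bromomalonate), at ring A–CHO, and at ring A–C4 (aryl iodide plus allyl alcohol).
- Enabling feature: C1 carries only C8a of ring A, C1' of the pendant ring, C2 and one hydrogen. It can therefore start as the formyl carbon of a ring-A benzaldehyde. As a diazo compound and then a carbene on palladium, it accepts first the aryl group and then the C2 carbanion.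
- Both aromatic rings are 4-benzyloxy-3-methoxyphenyl units, so one aryl iodide serves twice: as the source of ring A with C4–C3, and as the aryl partner at C1.
- Forward order: aryl iodide, 3-arylpropanal, alpha-malonylation (C2–C3), reduction and silylation, formylation of ring A para to OMe (C1), tosylhydrazone, palladium-catalysed closure of ring B, then demethoxycarbonylation, epimerisation and two deprotections.
- Stereochemistry: C3 comes from a catalyst-controlled enamine alkylation, C1 from C3 in the ring closure (1,3-cis), and C2 from thermodynamic equilibration to the all-trans ester.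

Key step: step 8

Assumption: the (2S,5R)-imidazolidinone is taken to leave the Re face of its E-enamine open, the mirror image of the accepted shielding model for the (2R,5S) catalyst, which leads to the (S)-aldehyde; if the sense were opposite, the antipodal catalyst would be used.

Step 1
Reactants: 1 4-iodo-2-methoxyphenol
Product: 2 1-(benzyloxy)-4-iodo-2-methoxybenzene
Conditions: BnBr, K2CO3, DMF, 23 °C
Reagents that add atoms: benzyl bromide, BrCc1ccccc1
Why: Williamson ether synthesis on the phenoxide, with benzyl chosen because both such groups leave together by hydrogenolysis in the last step.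

Step 2
Reactants: 2 1-(benzyloxy)-4-iodo-2-methoxybenzene; 3 allyl alcohol
Product: 4 3-[4-(benzyloxy)-3-methoxyphenyl]propanal
Conditions: Pd(OAc)2 (2 mol %), Bu4NCl, NaHCO3, DMF, 45 °C
Reagents that add atoms: none
Why: Heck arylation at the terminal alkene carbon followed by beta-hydride elimination towards the carbinol carbon and enol-to-aldehyde tautomerisation, the standard route from aryl iodides and allyl alcohol to 3-arylpropanals.

Step 3
Reactants: 4 3-[4-(benzyloxy)-3-methoxyphenyl]propanal; 5 dimethyl bromomalonate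
Product: 6 dimethyl 2-[(2S)-1-[4-(benzyloxy)-3-methoxyphenyl]-3-oxopropan-2-yl]propanedioate
Conditions: (2S,5R)-2-tert-butyl-3,5-dimethylimidazolidin-4-one·TfOH (20 mol %), Ru(bpy)3Cl2 (0.5 mol %), 2,6-lutidine, DMF, visible light, 23 °C (4 in excess)
Reagents that add atoms: none
Why: Enantioselective alpha-alkylation of an aldehyde by merged enamine and photoredox catalysis, well shown for 3-arylpropanals and bromomalonates, in which the malonyl radical from reductive C–Br cleavage adds to the open face of the E-enamine, forms C2–C3 and sets C3 as S under catalyst control.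

Step 4
Reactants: 6 dimethyl 2-[(2S)-1-[4-(benzyloxy)-3-methoxyphenyl]-3-oxopropan-2-yl]propanedioate
Product: 7 dimethyl 2-[(2S)-1-[4-(benzyloxy)-3-methoxyphenyl]-3-hydroxypropan-2-yl]propanedioate
Conditions: BH3·THF (0.5 equiv), THF, −30 °C; pH 7 buffer, cold work-up, crude used at once
Reagents that add atoms: none
Why: Chemoselective borane reduction of an aldehyde beside esters, chosen because it passes through a borate ester and not a free alkoxide, so neither closure of the gamma-hydroxy malonate to a butyrolactone nor enolisation at C3 is base-promoted.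

Step 5
Reactants: 7 dimethyl 2-[(2S)-1-[4-(benzyloxy)-3-methoxyphenyl]-3-hydroxypropan-2-yl]propanedioate
Product: 8 dimethyl 2-[(2S)-1-[4-(benzyloxy)-3-methoxyphenyl]-3-[(triisopropylsilyl)oxy]propan-2-yl]propanedioate
Conditions: TIPSOTf, 2,6-lutidine, CH2Cl2, −78 °C
Reagents that add atoms: triisopropylsilyl triflate, CC(C)[Si](OS(=O)(=O)C(F)(F)F)(C(C)C)C(C)C
Why: Silyl triflate silylation of a primary alcohol is fast enough at −78 °C to outrun lactonisation, and the triisopropylsilyl ether is chosen over a tert-butyldimethylsilyl ether because it should better withstand the acid of step 6, the carbonate of step 8, hot chloride and water in step 9 and methoxide in step 10.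

Step 6
Reactants: 8 dimethyl 2-[(2S)-1-[4-(benzyloxy)-3-methoxyphenyl]-3-[(triisopropylsilyl)oxy]propan-2-yl]propanedioate
Product: 9 dimethyl 2-[(2S)-1-[4-(benzyloxy)-2-formyl-5-methoxyphenyl]-3-[(triisopropylsilyl)oxy]propan-2-yl]propanedioate
Conditions: Cl2CHOMe, AgOTf, CH2Cl2, −78 °C; aq NaHCO3
Reagents that add atoms: dichloromethyl methyl ether, COC(Cl)Cl; water, O
Why: Rieche formylation, which should attack the only free ring position para to an oxygen substituent (para to OMe, ortho to the side chain, as is usual for 4-alkyl-1,2-dialkoxybenzenes), while silver triflate activation at −78 °C is known to spare phenol protecting groups.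

Step 7
Reactants: 9 dimethyl 2-[(2S)-1-[4-(benzyloxy)-2-formyl-5-methoxyphenyl]-3-[(triisopropylsilyl)oxy]propan-2-yl]propanedioate
Product: 10 (E)-N-tosylhydrazone of 9
Conditions: TsNHNH2, MeOH, 23 °C; recrystallisation
Reagents that add atoms: p-toluenesulfonyl hydrazide, Cc1ccc(cc1)S(=O)(=O)NN
Why: Condensation of an aromatic aldehyde with a sulfonyl hydrazide gives the E-hydrazone under neutral conditions that leave malonate and silyl ether alone, and a crystalline product would offer a point at which enantiopurity can be raised.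

Step 8
Reactants: 10 (E)-N-tosylhydrazone of 9; 2 1-(benzyloxy)-4-iodo-2-methoxybenzene
Product: 12 dimethyl (1R,3S)-7-(benzyloxy)-1-[4-(benzyloxy)-3-methoxyphenyl]-6-methoxy-3-{[(triisopropylsilyl)oxy]methyl}-3,4-dihydronaphthalene-2,2(1H)-dicarboxylate, via aryldiazomethane 11 (not isolated)
Conditions: Pd2(dba)3 (2.5 mol %), DPEphos (6 mol %), Cs2CO3 (3 equiv), 1,4-dioxane, 90 °C
Reagents that add atoms: none
Why: Proposed new method: Cs2CO3 converts the hydrazone into aryldiazomethane 11 (Bamford–Stevens) and the malonate into its caesium enolate while 2 adds oxidatively to zerovalent palladium; the arylpalladium iodide takes up 11 with loss of N2 to give a palladium carbene at C1, and 1,1-migratory insertion of the aryl group forms C1–C1' and a diarylmethylpalladium that has no beta-hydrogen and rests as an eta-3-benzyl complex over the pendant ring. The enolate carbon C2 then attacks C1 on the face opposite palladium (6-exo with respect to the eta-3-benzyl unit), which forms C1–C2, closes ring B and returns zerovalent palladium. The closest known reaction types are the cross-coupling of aryl halides with N-tosylhydrazones by carbene insertion, carbenylative cyclisations in which a stabilised carbanion or an amine tethered to the halide partner traps an eta-3-allyl- or eta-3-benzylpalladium, and the palladium-catalysed substitution of diarylmethyl carbonates by malonates; untested is a nucleophile that sits on the carbene partner next to a stereocentre. C1 is controlled by C3: allylic 1,3-strain in the planar enolate keeps C3–H in the enolate plane and CH2OTIPS anti to the forming bond (equatorial), the two C1-epimeric palladium species can interconvert through the strongly stabilised bis(4-alkoxyaryl)methyl cation, and the chair-like closure that places the charge-bearing pendant aryl in the outward pseudo-equatorial sector above the caesium-bridged enolate oxygens, not pseudo-axial over C3–H, should lead to the 1,3-cis (1R,3S) product. The step needs carbene capture to outrun azine formation, and C-attack by the tethered enolate to outrun sulfinate capture, protonation and direct arylation of the malonate; the slow release of 11 by sparingly soluble Cs2CO3, the six-membered closure, the hindered tertiary malonate carbon and the wide-bite-angle DPEphos, which favours a cationic eta-3-benzyl complex open to outer-sphere attack, all work in that direction. The closure is irreversible, and a C1 epimer would be removed by chromatography at this stage.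

Step 9
Reactants: 12 dimethyl (1R,3S)-7-(benzyloxy)-1-[4-(benzyloxy)-3-methoxyphenyl]-6-methoxy-3-{[(triisopropylsilyl)oxy]methyl}-3,4-dihydronaphthalene-2,2(1H)-dicarboxylate
Product: 13 methyl (1R,3S)-7-(benzyloxy)-1-[4-(benzyloxy)-3-methoxyphenyl]-6-methoxy-3-{[(triisopropylsilyl)oxy]methyl}-1,2,3,4-tetrahydronaphthalene-2-carboxylate (mixture of C2 epimers)
Conditions: LiCl, H2O, DMSO, 150 °C
Reagents that add atoms: none
Why: Krapcho demethoxycarbonylation (chloride attack at one ester methyl, loss of CO2, protonation of the ester enolate) removes the sacrificial ester, while C1 and C3 carry no acidic hydrogen and stay as set.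

Step 10
Reactants: 13 methyl (1R,3S)-tetralin-2-carboxylate (mixture of C2 epimers)
Product: 14 methyl (1R,2S,3S)-7-(benzyloxy)-1-[4-(benzyloxy)-3-methoxyphenyl]-6-methoxy-3-{[(triisopropylsilyl)oxy]methyl}-1,2,3,4-tetrahydronaphthalene-2-carboxylate
Conditions: NaOMe (0.3 equiv), MeOH–THF, 50 °C; AcOH quench
Reagents that add atoms: none
Why: Base-mediated epimerisation through the ester enolate under thermodynamic control, as used for 1-aryltetralin-2-carboxylates, should collect the material in the isomer with CO2Me equatorial and trans to both neighbours, which sets C2 as S.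

Step 11
Reactants: 14 methyl (1R,2S,3S)-7-(benzyloxy)-1-[4-(benzyloxy)-3-methoxyphenyl]-6-methoxy-3-{[(triisopropylsilyl)oxy]methyl}-1,2,3,4-tetrahydronaphthalene-2-carboxylate
Product: 15 methyl (1R,2S,3S)-7-(benzyloxy)-1-[4-(benzyloxy)-3-methoxyphenyl]-3-(hydroxymethyl)-6-methoxy-1,2,3,4-tetrahydronaphthalene-2-carboxylate
Conditions: TBAF, AcOH (1:1), THF, 23 °C
Reagents that add atoms: none
Why: Fluoride-mediated desilylation, buffered with acetic acid so that no alkoxide is left to epimerise C2 or attack the ester, the only lactone within reach being the strained trans-fused one.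

Step 12
Reactants: 15 methyl (1R,2S,3S)-7-(benzyloxy)-1-[4-(benzyloxy)-3-methoxyphenyl]-3-(hydroxymethyl)-6-methoxy-1,2,3,4-tetrahydronaphthalene-2-carboxylate
Product: 16 methyl (1R,2S,3S)-7-hydroxy-1-(4-hydroxy-3-methoxyphenyl)-3-(hydroxymethyl)-6-methoxy-1,2,3,4-tetrahydronaphthalene-2-carboxylate (CNP0241585.1)
Conditions: H2 (1 atm), 10 % Pd/C, EtOAc–MeOH, 23 °C
Reagents that add atoms: none
Why: Catalytic hydrogenolysis of the two aryl benzyl ethers under neutral conditions touches no stereocentre and leaves ester, alcohol and the C1–aryl bonds intact.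

**Compound list**

1 | 4-iodo-2-methoxyphenol | COc1cc(I)ccc1O | starting material
2 | 1-(benzyloxy)-4-iodo-2-methoxybenzene | Ic1ccc(OCc2ccccc2)c(OC)c1 | intermediate
3 | allyl alcohol | C=CCO | starting material
4 | 3-[4-(benzyloxy)-3-methoxyphenyl]propanal | O=CCCc1ccc(OCc2ccccc2)c(OC)c1 | intermediate
5 | dimethyl bromomalonate | COC(=O)C(Br)C(=O)OC | starting material
6 | dimethyl 2-[(2S)-1-[4-(benzyloxy)-3-methoxyphenyl]-3-oxopropan-2-yl]propanedioate | COC(=O)C(C(=O)OC)[C@@H](C=O)Cc1ccc(OCc2ccccc2)c(OC)c1 | intermediate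
7 | dimethyl 2-[(2S)-1-[4-(benzyloxy)-3-methoxyphenyl]-3-hydroxypropan-2-yl]propanedioate | COC(=O)C(C(=O)OC)[C@@H](CO)Cc1ccc(OCc2ccccc2)c(OC)c1 | intermediate
8 | dimethyl 2-[(2S)-1-[4-(benzyloxy)-3-methoxyphenyl]-3-[(triisopropylsilyl)oxy]propan-2-yl]propanedioate | COC(=O)C(C(=O)OC)[C@@H](CO[Si](C(C)C)(C(C)C)C(C)C)Cc1ccc(OCc2ccccc2)c(OC)c1 | intermediate
9 | dimethyl 2-[(2S)-1-[4-(benzyloxy)-2-formyl-5-methoxyphenyl]-3-[(triisopropylsilyl)oxy]propan-2-yl]propanedioate | COC(=O)C(C(=O)OC)[C@@H](CO[Si](C(C)C)(C(C)C)C(C)C)Cc1cc(OC)c(OCc2ccccc2)cc1C=O | intermediate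
10 | (E)-N-tosylhydrazone of 9 (S at C3) | COC(=O)C(C(=O)OC)[C@@H](CO[Si](C(C)C)(C(C)C)C(C)C)Cc1cc(OC)c(OCc2ccccc2)cc1/C=N/NS(=O)(=O)c1ccc(C)cc1 | intermediate
11 | dimethyl 2-[(2S)-1-[4-(benzyloxy)-2-(diazomethyl)-5-methoxyphenyl]-3-[(triisopropylsilyl)oxy]propan-2-yl]propanedioate | COC(=O)C(C(=O)OC)[C@@H](CO[Si](C(C)C)(C(C)C)C(C)C)Cc1cc(OC)c(OCc2ccccc2)cc1C=[N+]=[N-] | intermediate
12 | dimethyl (1R,3S)-7-(benzyloxy)-1-[4-(benzyloxy)-3-methoxyphenyl]-6-methoxy-3-{[(triisopropylsilyl)oxy]methyl}-3,4-dihydronaphthalene-2,2(1H)-dicarboxylate | COC(=O)C1(C(=O)OC)[C@@H](CO[Si](C(C)C)(C(C)C)C(C)C)Cc2cc(OC)c(OCc3ccccc3)cc2[C@H]1c1ccc(OCc2ccccc2)c(OC)c1 | intermediate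
13 | methyl (1R,3S)-7-(benzyloxy)-1-[4-(benzyloxy)-3-methoxyphenyl]-6-methoxy-3-{[(triisopropylsilyl)oxy]methyl}-1,2,3,4-tetrahydronaphthalene-2-carboxylate, C2 epimers | COC(=O)C1[C@@H](CO[Si](C(C)C)(C(C)C)C(C)C)Cc2cc(OC)c(OCc3ccccc3)cc2[C@H]1c1ccc(OCc2ccccc2)c(OC)c1 | intermediate
14 | methyl (1R,2S,3S)-7-(benzyloxy)-1-[4-(benzyloxy)-3-methoxyphenyl]-6-methoxy-3-{[(triisopropylsilyl)oxy]methyl}-1,2,3,4-tetrahydronaphthalene-2-carboxylate | COC(=O)[C@@H]1[C@@H](CO[Si](C(C)C)(C(C)C)C(C)C)Cc2cc(OC)c(OCc3ccccc3)cc2[C@H]1c1ccc(OCc2ccccc2)c(OC)c1 | intermediate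
15 | methyl (1R,2S,3S)-7-(benzyloxy)-1-[4-(benzyloxy)-3-methoxyphenyl]-3-(hydroxymethyl)-6-methoxy-1,2,3,4-tetrahydronaphthalene-2-carboxylate | COC(=O)[C@@H]1[C@@H](CO)Cc2cc(OC)c(OCc3ccccc3)cc2[C@H]1c1ccc(OCc2ccccc2)c(OC)c1 | intermediate
16 | methyl (1R,2S,3S)-7-hydroxy-1-(4-hydroxy-3-methoxyphenyl)-3-(hydroxymethyl)-6-methoxy-1,2,3,4-tetrahydronaphthalene-2-carboxylate | COC(=O)[C@@H]1[C@@H](CO)Cc2cc(OC)c(O)cc2[C@H]1c1ccc(O)c(OC)c1 | target

Total step count: 12. Longest linear sequence: 12 steps (1 to 16); compound 2 enters the line twice, in steps 2 and 8.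

**Steps most likely to fail**

Risk 1, step 8. Several things may go wrong here.
- The diazo compound may dimerise to the azine.
- The diarylmethylpalladium may be taken by sulfinate or by a proton before the enolate reaches C1.
- The ring may close with poor facial selectivity at C1, because peri contact with C8–H and gauche contact with the geminal esters push the pendant aryl towards the pseudo-axial position.

The fallback uses known chemistry only, sets out from 8 and comes back at 16. It fixes C1 by hydrogen delivery instead of by ring closure. One ester of 8 is saponified with KOH (1 equiv) in MeOH to the malonic half-ester F1. Trifluoroacetic anhydride in CH2Cl2 at 0 °C closes it by intramolecular Friedel–Crafts acylation para to OMe to the 1-tetralone-2-carboxylate F2. NaH and PhNTf2 give the enol triflate F3. Suzuki coupling with commercial 4-benzyloxy-3-methoxyphenylboronic acid (Pd(PPh3)4, K2CO3, dioxane–water) gives the 1-aryl-3,4-dihydronaphthalene-2-carboxylate F4. Hydrogenation over Pd/C under a few bar of H2 should add hydrogen to the face away from CH2OTIPS and remove both benzyl groups, giving the all-cis ester F5. NaOMe in MeOH then epimerises C2 to the all-trans ester F6, and buffered TBAF gives 16.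

Risk 2, step 4. The gamma-hydroxy malonate may close to the butyrolactone with loss of methanol before it can be silylated. The fallback sets out from 6 and comes back at 8, and it accepts the lactone instead of racing it. Compound 6 is reduced with NaBH4 in MeOH, and 7 is allowed to close to the alpha-methoxycarbonyl butyrolactone F7. Excess aqueous KOH opens the lactone and hydrolyses the ester to the dipotassium hydroxy malonate F8. This salt is silylated with TIPSCl and imidazole in DMF, the silyl esters falling off in an aqueous K2CO3 wash. Cold acidification gives the silyloxy malonic acid F9, and TMSCHN2 in MeOH–toluene re-esterifies both acids to 8.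

Risk 3, step 6. The strong acid released during formylation may strip the benzyl or silyl ether, or the electrophile may attack a wrong ring position. The fallback sets out from 8 and comes back at 9, and it replaces electrophilic formylation by halogenation, neutral cross-coupling and alkene cleavage. NBS in MeCN at 0 °C brominates para to OMe to the aryl bromide F10. Base-free Stille coupling with tributyl(vinyl)stannane (Pd(PPh3)4, toluene, 100 °C) forms no malonate enolate, so intramolecular arylation is avoided, and it gives the styrene F11. Lemieux–Johnson cleavage (OsO4 cat., NaIO4, 2,6-lutidine, dioxane–water) then gives 9.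

**Further compounds**

F1 | step 8 | 3-methoxy-3-oxo-2-[(2S)-1-[4-(benzyloxy)-3-methoxyphenyl]-3-[(triisopropylsilyl)oxy]propan-2-yl]propanoic acid (C2 epimers) | COC(=O)C(C(O)=O)[C@@H](CO[Si](C(C)C)(C(C)C)C(C)C)Cc1ccc(OCc2ccccc2)c(OC)c1
F2 | step 8 | methyl (3S)-7-(benzyloxy)-6-methoxy-1-oxo-3-{[(triisopropylsilyl)oxy]methyl}-1,2,3,4-tetrahydronaphthalene-2-carboxylate | COC(=O)C1C(=O)c2cc(OCc3ccccc3)c(OC)cc2C[C@@H]1CO[Si](C(C)C)(C(C)C)C(C)C
F3 | step 8 | methyl (3S)-7-(benzyloxy)-6-methoxy-1-[(trifluoromethylsulfonyl)oxy]-3-{[(triisopropylsilyl)oxy]methyl}-3,4-dihydronaphthalene-2-carboxylate | COC(=O)C1=C(OS(=O)(=O)C(F)(F)F)c2cc(OCc3ccccc3)c(OC)cc2C[C@@H]1CO[Si](C(C)C)(C(C)C)C(C)C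
F4 | step 8 | methyl (3S)-7-(benzyloxy)-1-[4-(benzyloxy)-3-methoxyphenyl]-6-methoxy-3-{[(triisopropylsilyl)oxy]methyl}-3,4-dihydronaphthalene-2-carboxylate | COC(=O)C1=C(c2ccc(OCc3ccccc3)c(OC)c2)c2cc(OCc3ccccc3)c(OC)cc2C[C@@H]1CO[Si](C(C)C)(C(C)C)C(C)C
F5 | step 8 | methyl (1R,2R,3S)-7-hydroxy-1-(4-hydroxy-3-methoxyphenyl)-6-methoxy-3-{[(triisopropylsilyl)oxy]methyl}-1,2,3,4-tetrahydronaphthalene-2-carboxylate (all-cis) | COC(=O)[C@H]1[C@@H](CO[Si](C(C)C)(C(C)C)C(C)C)Cc2cc(OC)c(O)cc2[C@H]1c1ccc(O)c(OC)c1
F6 | step 8 | methyl (1R,2S,3S)-7-hydroxy-1-(4-hydroxy-3-methoxyphenyl)-6-methoxy-3-{[(triisopropylsilyl)oxy]methyl}-1,2,3,4-tetrahydronaphthalene-2-carboxylate (all-trans) | COC(=O)[C@@H]1[C@@H](CO[Si](C(C)C)(C(C)C)C(C)C)Cc2cc(OC)c(O)cc2[C@H]1c1ccc(O)c(OC)c1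
F7 | step 4 | methyl (4S)-4-[4-(benzyloxy)-3-methoxybenzyl]-2-oxotetrahydrofuran-3-carboxylate (C3 epimers) | COC(=O)C1C(=O)OC[C@H]1Cc1ccc(OCc2ccccc2)c(OC)c1
F8 | step 4 | dipotassium 2-[(2S)-1-[4-(benzyloxy)-3-methoxyphenyl]-3-hydroxypropan-2-yl]propanedioate | [K+].[K+].[O-]C(=O)C(C([O-])=O)[C@@H](CO)Cc1ccc(OCc2ccccc2)c(OC)c1
F9 | step 4 | 2-[(2S)-1-[4-(benzyloxy)-3-methoxyphenyl]-3-[(triisopropylsilyl)oxy]propan-2-yl]propanedioic acid | OC(=O)C(C(O)=O)[C@@H](CO[Si](C(C)C)(C(C)C)C(C)C)Cc1ccc(OCc2ccccc2)c(OC)c1
F10 | step 6 | dimethyl 2-[(2S)-1-[4-(benzyloxy)-2-bromo-5-methoxyphenyl]-3-[(triisopropylsilyl)oxy]propan-2-yl]propanedioate | COC(=O)C(C(=O)OC)[C@@H](CO[Si](C(C)C)(C(C)C)C(C)C)Cc1cc(OC)c(OCc2ccccc2)cc1Br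
F11 | step 6 | dimethyl 2-[(2S)-1-[4-(benzyloxy)-2-ethenyl-5-methoxyphenyl]-3-[(triisopropylsilyl)oxy]propan-2-yl]propanedioate | COC(=O)C(C(=O)OC)[C@@H](CO[Si](C(C)C)(C(C)C)C(C)C)Cc1cc(OC)c(OCc2ccccc2)cc1C=C
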